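The carbocycle (ring B: C4a–C5–C6–C7–C8–C8a) carries its two stereocentres, C5 and C8, cis and 1,4 to each other on either side of the ring-fusion bond C4a–C8a. That pattern is the signature of a Diels–Alder reaction. An enantioselective, iminium-catalysed cycloaddition of acrolein to a (1E,3E)-1-methoxy-4-alkyl diene forms C4a–C5 and C8a–C8 at once and sets both centres. The precursor is an acyclic dienyl methyl ether plus a three-carbon enal. The formyl group on C8a is only an activating group: it is later excised to a ketone, on which the N-methoxy-4-pyridone (ring A) is built.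

Key step: step 3

Remark: atom labels follow the quinolin-4(1H)-one skeleton of the target (N1, C2, C3, C4, C4a, C5–C8, C8a); (2E)-3-methoxyprop-2-enal, 5-phenylpent-1-ene and N,2-dimethoxy-N-methylacetamide are taken as catalogue compounds.

Step 1
Reactants: 1 (2E)-3-methoxyprop-2-enal
Product: 2 (1E,3E)-1-iodo-4-methoxybuta-1,3-diene
Conditions: CrCl2, CHI3, THF, 0 °C, dark
Reagents that add atoms: iodoform, IC(I)I
Why: Takai iodo-olefination, in which the geminal dichromium reagent made from CHI3 and CrCl2 adds to the aldehyde and eliminates to the E-vinyl iodide, should leave the enol ether untouched and give the future C5=C6 bond trans.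

Step 2
Reactants: 3 5-phenylpent-1-ene; 2 (1E,3E)-1-iodo-4-methoxybuta-1,3-diene
Product: 5 (1E,3E)-1-methoxy-9-phenylnona-1,3-diene, via alkylborane 4 (not isolated)
Conditions: 9-BBN-H, THF, 0 °C → rt; then 2, PdCl2(dppf) [dppf = 1,1'-bis(diphenylphosphino)ferrocene], aq. K3PO4, DMF, rt
Reagents that add atoms: none
Why: Anti-Markovnikov hydroboration followed by B-alkyl Suzuki–Miyaura coupling joins the primary borane to the dienyl iodide with retention of alkene geometry, and the basic medium protects the enol ether.

Step 3
Reactants: 5 (1E,3E)-1-methoxy-9-phenylnona-1,3-diene; 6 acrolein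
Product: 7 (1S,2R,5R)-2-methoxy-5-(5-phenylpentyl)cyclohex-3-ene-1-carbaldehyde
Conditions: (5R)-5-benzyl-2,2,3-trimethylimidazolidin-4-one hydrochloride (20 mol %), acrolein (3 equiv), MeCN/H2O 95:5, −20 °C
Reagents that add atoms: none
Why: Acrolein condenses with the secondary amine to an (E)-iminium ion whose lowered LUMO undergoes a concerted, asynchronous Diels–Alder reaction with the electron-rich diene; the closest known reaction type is the imidazolidinone-catalysed cycloaddition of enals to 1-oxygenated butadienes. Ring B is closed by an intermolecular [4+2] cycloaddition that is suprafacial on both partners, C4a–C5 forming slightly ahead of C8a–C8. The 1-methoxy donor makes C5 the nucleophilic terminus, so C5 goes to the β-carbon (C4a) and the methoxy-bearing C8 to the formyl-bearing carbon (C8a), which is the "ortho" orientation the target needs. C5 and C8 come out cis because both ends of the (1E,3E)-diene add to the same face; their absolute sense is set by the benzyl arm of the (5R)-catalyst, which leaves only the Re face of the iminium α-carbon open, in combination with the endo transition state (formyl under the diene), which also sets C8a. Endo selectivity is needed as much as facial selectivity, since the exo adduct would carry the mirror-image C5/C8 pair, so the minor exo isomer is removed by chromatography before C8a is made planar; low temperature and excess acrolein hold back hydrolysis of the enol ether.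

Step 4
Reactants: 7 (1S,2R,5R)-2-methoxy-5-(5-phenylpentyl)cyclohex-3-ene-1-carbaldehyde
Product: 8 (1S,2R,5S)-2-methoxy-5-(5-phenylpentyl)cyclohexane-1-carbaldehyde
Conditions: H2 (1 atm), 10% Pd/C (palladium on carbon), EtOAc, rt
Reagents that add atoms: none
Why: Heterogeneous hydrogenation should saturate the cis-disubstituted C6=C7 alkene well before it touches the aldehyde or the phenyl ring; it creates no stereocentre and leaves C5 and C8 as they are.

Step 5
Reactants: 8 (1S,2R,5S)-2-methoxy-5-(5-phenylpentyl)cyclohexane-1-carbaldehyde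
Product: 9 tert-butyl({[(2R,5S)-2-methoxy-5-(5-phenylpentyl)cyclohexylidene]methyl}oxy)dimethylsilane (E/Z mixture at the enol ether)
Conditions: TBSOTf, Et3N, CH2Cl2, 0 °C
Reagents that add atoms: tert-butyldimethylsilyl trifluoromethanesulfonate, CC(C)(C)[Si](C)(C)OS(=O)(=O)C(F)(F)F
Why: Soft enolization of the aldehyde (silyl triflate plus amine) gives the silyl enol ether, which turns the formyl carbon into an alkene carbon that can be cut off and makes C8a planar.

Step 6
Reactants: 9 tert-butyl({[(2R,5S)-2-methoxy-5-(5-phenylpentyl)cyclohexylidene]methyl}oxy)dimethylsilane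
Product: 10 (2R,5S)-2-methoxy-5-(5-phenylpentyl)cyclohexan-1-one
Conditions: O3, CH2Cl2, −78 °C; then Me2S, −78 °C → rt
Reagents that add atoms: ozone, [O-][O+]=O
Why: Ozonolysis of the electron-rich enol ether double bond with reductive work-up excises the former formyl carbon as a silyl formate and leaves the C8a ketone under neutral conditions, so the α-methoxy centre C8 is not enolized.

Step 7
Reactants: 10 (2R,5S)-2-methoxy-5-(5-phenylpentyl)cyclohexan-1-one; 11 N,2-dimethoxy-N-methylacetamide
Product: 13 (3S,6R)-6-methoxy-2-(methoxyacetyl)-3-(5-phenylpentyl)cyclohexan-1-one (C2 epimers and enol forms), via lithium enolate 12 (not isolated)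
Conditions: LiN(iPr)2, THF, −78 °C; then 11, −78 → 0 °C; aq. NH4Cl
Reagents that add atoms: none
Why: Kinetic deprotonation should take the CH2 group C4a rather than the methoxy-bearing methine C8, and Claisen-type C-acylation by the N-methoxy-N-methylamide stops at the chelated tetrahedral adduct until work-up, so the diketone cannot quench the enolate; the new centre at C4a becomes sp2 later.

Step 8
Reactants: 13 (3S,6R)-6-methoxy-2-(methoxyacetyl)-3-(5-phenylpentyl)cyclohexan-1-one
Product: 15 (5S,8R)-1,3,8-trimethoxy-2-methyl-5-(5-phenylpentyl)-5,6,7,8-tetrahydroquinolin-4(1H)-one, via enaminone 14 (not isolated)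
Conditions: MeC(OMe)2NMe2, toluene, 90 °C; then MeONH2·HCl, EtOH/AcOH, 70 °C
Reagents that add atoms: N,N-dimethylacetamide dimethyl acetal, CC(OC)(OC)N(C)C; O-methylhydroxylamine hydrochloride, CON.Cl
Why: The amide acetal condenses at the only methylene flanked by carbonyl and methoxy (C3) to give the enaminone, and O-methylhydroxylamine then exchanges the dimethylamino group and condenses with the C8a carbonyl (amine exchange and cyclodehydration to the 4-pyridone), aromatization driving the sequence without touching C5 or C8.

Compound list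
1 | (2E)-3-methoxyprop-2-enal | CO/C=C/C=O | starting material
2 | (1E,3E)-1-iodo-4-methoxybuta-1,3-diene | CO/C=C/C=C/I | intermediate
3 | 5-phenylpent-1-ene | C=CCCCc1ccccc1 | starting material
4 | 9-(5-phenylpentyl)-9-borabicyclo[3.3.1]nonane | C(CCCCc1ccccc1)B1C2CCCC1CCC2 | intermediate
5 | (1E,3E)-1-methoxy-9-phenylnona-1,3-diene | CO/C=C/C=C/CCCCCc1ccccc1 | intermediate
6 | acrolein (prop-2-enal) | C=CC=O | starting material
7 | (1S,2R,5R)-2-methoxy-5-(5-phenylpentyl)cyclohex-3-ene-1-carbaldehyde | O=C[C@H]1C[C@@H](CCCCCc2ccccc2)C=C[C@H]1OC | intermediate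
8 | (1S,2R,5S)-2-methoxy-5-(5-phenylpentyl)cyclohexane-1-carbaldehyde | O=C[C@H]1C[C@@H](CCCCCc2ccccc2)CC[C@H]1OC | intermediate
9 | tert-butyl({[(2R,5S)-2-methoxy-5-(5-phenylpentyl)cyclohexylidene]methyl}oxy)dimethylsilane, E/Z mixture | CC(C)(C)[Si](C)(C)OC=C1C[C@@H](CCCCCc2ccccc2)CC[C@H]1OC | intermediate
10 | (2R,5S)-2-methoxy-5-(5-phenylpentyl)cyclohexan-1-one | O=C1C[C@@H](CCCCCc2ccccc2)CC[C@H]1OC | intermediate
11 | N,2-dimethoxy-N-methylacetamide | COCC(=O)N(C)OC | starting material
12 | lithium (3S,6R)-6-methoxy-3-(5-phenylpentyl)cyclohex-1-en-1-olate | [Li]OC1=C[C@@H](CCCCCc2ccccc2)CC[C@H]1OC | intermediate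
13 | (3S,6R)-6-methoxy-2-(methoxyacetyl)-3-(5-phenylpentyl)cyclohexan-1-one | COCC(=O)C1[C@@H](CCCCCc2ccccc2)CC[C@@H](OC)C1=O | intermediate
14 | (3S,6R)-2-[3-(dimethylamino)-2-methoxybut-2-enoyl]-6-methoxy-3-(5-phenylpentyl)cyclohexan-1-one | CN(C)C(C)=C(OC)C(=O)C1[C@@H](CCCCCc2ccccc2)CC[C@@H](OC)C1=O | intermediate
15 | (5S,8R)-1,3,8-trimethoxy-2-methyl-5-(5-phenylpentyl)-5,6,7,8-tetrahydroquinolin-4(1H)-one (waltherione H) | COc1c(C)n(OC)c2c(c1=O)[C@@H](CCCCCc1ccccc1)CC[C@H]2OC | target

Total step count: 8. Longest linear sequence: 8 steps (1 → 2 → 5 → 7 → 8 → 9 → 10 → 13 → 15).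

Steps most likely to fail

Step 3. Hydrolysis of the enol ether of the diene by the aqueous ammonium salt may outrun the cycloaddition, or endo and facial control may erode so that the enantiomeric purity at C5/C8 falls. The fallback sets out from 5 and uses an anhydrous chiral Lewis acid instead of iminium activation. The dienophile is 2,2,2-trifluoroethyl acrylate. The catalyst is the triflimide (HNTf2) salt of the diphenylprolinol-derived oxazaborolidine 3,3-diphenyl-1-(2-methylphenyl)tetrahydro-1H,3H-pyrrolo[1,2-c][1,3,2]oxazaborole, taken in the enantiomeric form that the accepted facial model assigns to the required diene face, in CH2Cl2 at −78 °C. This should give the endo ester 2,2,2-trifluoroethyl (1S,2R,5R)-2-methoxy-5-(5-phenylpentyl)cyclohex-3-ene-1-carboxylate F1. Half-reduction with iBu2AlH (CH2Cl2, −78 °C) comes back to the route at 7.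

Step 7. Slow acyl transfer may let the kinetic enolate exchange protons with unreacted ketone, so that regiocontrol is lost and C8 epimerizes. The fallback sets out from 10 and replaces acyl transfer by aldol addition and oxidation. The same enolate (LiN(iPr)2, THF, −78 °C) is trapped at once by methoxyacetaldehyde to give (3S,6R)-2-(1-hydroxy-2-methoxyethyl)-6-methoxy-3-(5-phenylpentyl)cyclohexan-1-one F2 as a mixture at the two new centres. Swern oxidation ((COCl)2, DMSO; Et3N, −78 °C) comes back to the route at 13.

Step 8. The enol oxygen may close onto C2 faster than nitrogen is taken up, so that the 4-pyranone accumulates and the weakly nucleophilic alkoxyamine does not exchange the ring oxygen next to the hindered C8a. The fallback sets out from 13 and makes the ring-oxygen exchange a separate, deliberate operation. The enaminone 14 is closed with acid (AcOH, 80 °C) to (5S,8R)-3,8-dimethoxy-2-methyl-5-(5-phenylpentyl)-5,6,7,8-tetrahydro-4H-chromen-4-one F3. The ring oxygen is exchanged with NH2OH·HCl in pyridine/EtOH at reflux to give (5S,8R)-1-hydroxy-3,8-dimethoxy-2-methyl-5-(5-phenylpentyl)-5,6,7,8-tetrahydroquinolin-4(1H)-one F4. O-Methylation (MeI, K2CO3, DMF) comes back to the route at 15.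

Further compounds
F1 | step 3 | 2,2,2-trifluoroethyl (1S,2R,5R)-2-methoxy-5-(5-phenylpentyl)cyclohex-3-ene-1-carboxylate | O=C(OCC(F)(F)F)[C@H]1C[C@@H](CCCCCc2ccccc2)C=C[C@H]1OC
F2 | step 7 | (3S,6R)-2-(1-hydroxy-2-methoxyethyl)-6-methoxy-3-(5-phenylpentyl)cyclohexan-1-one | COCC(O)C1[C@@H](CCCCCc2ccccc2)CC[C@@H](OC)C1=O
F3 | step 8 | (5S,8R)-3,8-dimethoxy-2-methyl-5-(5-phenylpentyl)-5,6,7,8-tetrahydro-4H-chromen-4-one | COc1c(C)oc2c(c1=O)[C@@H](CCCCCc1ccccc1)CC[C@H]2OC
F4 | step 8 | (5S,8R)-1-hydroxy-3,8-dimethoxy-2-methyl-5-(5-phenylpentyl)-5,6,7,8-tetrahydroquinolin-4(1H)-one | COc1c(C)n(O)c2c(c1=O)[C@@H](CCCCCc1ccccc1)CC[C@H]2OC
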